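## Retrosynthetic overview

1. The last step removes four silyl groups with fluoride. Before that, the ring-A tetrahydrofuran (O3–C4) is re-closed from a furofuranone with LiAlH4, then MsCl.
2. The key C5–C6 bond and the second ring come from a Rh(II)-carbenoid insertion. An α-diazo-γ-lactone inserts into the benzylic C–H of its own ring-B benzyl ether, which places that aryl group 6-endo.
3. That ether is made by joining a (4S,5R)-4-hydroxymethyl-5-aryl lactone (ring A half) to a ring-B/ring-C benzylic trichloroacetimidate.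
4. The lactone comes from Ir-catalysed transfer-hydrogenative (hydroxymethyl)allylation of silylated vanillin with vinylethylene carbonate (sets C1 and C2), then hydroboration and oxidative lactonisation. Vanillin is built from p-cresol.
5. The B/C half comes from Rh(II) O–H insertion of an aroyl diazoacetate into 4-bromosyringol (8''-O-4' bond), then a new ATH–DKR (sets C7'' and C8''). Both arenes come from resorcinol. Ring order: lactone, then THF by C–H insertion, then lactone converted into the second THF.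

**Labels.** The core is numbered as 3,7-dioxabicyclo[3.3.0]octane, with C2 bearing ring A and C6 bearing ring B.
- ArA = 3-methoxy-4-(triisopropylsilyloxy)phenyl.
- ArC = 3,5-dimethoxy-4-(triisopropylsilyloxy)phenyl.
- ArB = 3,5-dimethoxy-4-{[(1R,2R)-1,3-bis(tert-butyldimethylsilyloxy)-1-ArC-propan-2-yl]oxy}phenyl.

**Assumption.** The (R)-SEGPHOS iridium catalyst is taken to add to the aldehyde Re face, as this ligand family does in the parent allylations. If the sense is opposite, (S)-SEGPHOS is used and nothing else changes.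

## Route

Step 1
Reactants: 1 resorcinol
Product: 2 1,3-dimethoxybenzene
Conditions: Me2SO4 (2.4 equiv), K2CO3, acetone, reflux
Reagents that add atoms: dimethyl sulfate COS(=O)(=O)OC
Why: Williamson O-methylation of both phenols under weak base is clean and creates no stereocentre.

Step 2
Reactants: 2 1,3-dimethoxybenzene
Product: 5 2,6-dimethoxyphenol (syringol), via aryllithium 3 (not isolated), via dimethyl arylboronate 4 (not isolated)
Conditions: n-BuLi, THF, 0 °C to rt; B(OMe)3, −78 °C to rt; AcOH, 30% H2O2, 0 °C to rt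
Reagents that add atoms: hydrogen peroxide OO
Why: Directed ortho-metalation occurs only at C2 between the two methoxy groups, and borylation–peroxide oxidation turns that carbanion into the phenol.

Step 3
Reactants: 5 syringol
Product: 6 syringaldehyde
Conditions: hexamethylenetetramine, TFA, reflux; then 4 M HCl
Reagents that add atoms: hexamethylenetetramine C1N2CN3CN1CN(C2)C3; water O
Why: Duff formylation goes para to the free OH because both ortho positions are blocked.

Step 4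
Reactants: 6 syringaldehyde
Product: 7 ArC-CHO (O-TIPS-syringaldehyde)
Conditions: TIPSCl, imidazole, DMAP (cat.), DMF, 50 °C
Reagents that add atoms: triisopropylsilyl chloride CC(C)[Si](Cl)(C(C)C)C(C)C
Why: Silylation of the acidic phenol gives an aryl TIPS ether that withstands the later bases and hydrides and leaves with fluoride at the end.

Step 5
Reactants: 7 ArC-CHO; 8 ethyl diazoacetate
Product: 10 ethyl 2-diazo-3-hydroxy-3-ArC-propanoate (racemic), via lithiated diazoacetate 9 (not isolated)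
Conditions: LDA, THF, −78 °C; then 7; AcOH quench
Reagents that add atoms: none
Why: Aldol-type addition of lithiated ethyl diazoacetate to the aldehyde is fast at −78 °C, and the racemic carbinol centre is erased in the next step.

Step 6
Reactants: 10 diazo hydroxy ester
Product: 11 ethyl 2-diazo-3-oxo-3-ArC-propanoate
Conditions: Dess–Martin periodinane, CH2Cl2, rt
Reagents that add atoms: none
Why: Dess–Martin oxidation converts α-diazo-β-hydroxy esters into α-diazo-β-keto esters without touching the diazo group or the silyl ether.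

Step 7
Reactants: 5 syringol
Product: 12 4-bromo-2,6-dimethoxyphenol
Conditions: NBS (1.0 equiv), CH2Cl2, −40 to 0 °C
Reagents that add atoms: N-bromosuccinimide O=C1CCC(=O)N1Br
Why: Electrophilic aromatic bromination is directed para by the free phenol, and the bromide later serves as a masked benzylic carbon.

Step 8
Reactants: 11 diazo keto ester; 12 4-bromo-2,6-dimethoxyphenol
Product: 13 ethyl 2-(4-bromo-2,6-dimethoxyphenoxy)-3-oxo-3-ArC-propanoate (racemic)
Conditions: Rh2(OAc)4 (1 mol%), 12 (1.2 equiv), toluene, 80 °C, slow addition of 11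
Reagents that add atoms: none
Why: Rhodium-carbenoid O–H insertion couples even a hindered phenol to the acceptor/acceptor carbene and forms the 8''-O-4' bond; the new centre is configurationally labile, which the next step exploits.

Step 9
Reactants: 13 α-aryloxy β-keto ester
Product: 14 ethyl (2S,3R)-2-(4-bromo-2,6-dimethoxyphenoxy)-3-hydroxy-3-ArC-propanoate
Conditions: RuCl[(S,S)-TsDPEN](mesitylene) (2 mol%), HCO2H/Et3N (5:2), CH2Cl2, 35 °C
Reagents that add atoms: none
Why: Proposed new method: asymmetric transfer hydrogenation with dynamic kinetic resolution of an α-aryloxy β-keto ester carrying a 2,6-disubstituted aryl ether, a substrate class not yet shown; C2 racemises quickly through the enol in HCO2H/Et3N, the (S,S)-Ru–H/N–H catalyst selects the aryl-ketone face through its CH/π contact as with acetophenones (giving 3R), and the non-chelating outer-sphere hydride transfer follows a polar Felkin–Anh geometry with the bulky C–OAr bond anti to hydride, so only the 2S enantiomer reacts and the syn (threo) product forms; the closest known reaction type is Noyori–Ikariya ATH–DKR of α-alkoxy and α-amido β-keto esters.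

Step 10
Reactants: 14 syn hydroxy ester
Product: 15 (1R,2R)-2-(4-bromo-2,6-dimethoxyphenoxy)-1-ArC-propane-1,3-diol
Conditions: LiBH4, THF, 0 °C to rt
Reagents that add atoms: none
Why: Borohydride reduction of the activated α-aryloxy ester is mild enough to leave both stereocentres and the aryl bromide untouched.

Step 11
Reactants: 15 diol
Product: 16 ArB-Br
Conditions: TBSOTf (2.5 equiv), 2,6-lutidine, CH2Cl2, 0 °C
Reagents that add atoms: tert-butyldimethylsilyl triflate CC(C)(C)[Si](C)(C)OS(=O)(=O)C(F)(F)F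
Why: Silyl triflate with a hindered base silylates both the primary and the crowded benzylic hydroxyl without ionising the benzylic centre.

Step 12
Reactants: 16 ArB-Br
Product: 19 ArB-CH2OH, via aryllithium 17 (not isolated), via aldehyde 18 (not isolated)
Conditions: n-BuLi, THF, −78 °C; DMF, −78 to 0 °C; MeOH, NaBH4, 0 °C
Reagents that add atoms: N,N-dimethylformamide CN(C)C=O
Why: Bromine–lithium exchange, Bouveault formylation and in-flask borohydride reduction install the benzylic carbon at the unhindered position para to the ether.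

Step 13
Reactants: 19 ArB-CH2OH
Product: 20 ArB-CH2 trichloroacetimidate
Conditions: Cl3CCN, DBU (10 mol%), CH2Cl2, 0 °C
Reagents that add atoms: trichloroacetonitrile N#CC(Cl)(Cl)Cl
Why: Base-catalysed addition of the alcohol to trichloroacetonitrile gives a benzylating agent of PMB-like reactivity that works under near-neutral conditions.

Step 14
Reactants: 21 p-cresol
Product: 22 2-bromo-4-methylphenol
Conditions: Br2 (1.0 equiv), CH2Cl2, 0 °C
Reagents that add atoms: bromine BrBr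
Why: Electrophilic bromination goes ortho to OH because the para position is blocked by methyl.

Step 15
Reactants: 22 2-bromo-4-methylphenol
Product: 23 2-methoxy-4-methylphenol (creosol)
Conditions: NaOMe, CuBr (10 mol%), MeOH/DMF, 110 °C; aq. HCl
Reagents that add atoms: sodium methoxide C[O-].[Na+]
Why: Copper-catalysed Ullmann-type methoxylation of ortho-bromophenols is an established C–O coupling.

Step 16
Reactants: 23 creosol
Product: 24 vanillin
Conditions: Co(OAc)2 (2 mol%), NaOH, O2 (1 atm), MeOH, 65 °C; aq. HCl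
Reagents that add atoms: dioxygen O=O
Why: Cobalt-catalysed aerobic benzylic oxidation of para-cresolates proceeds through the quinone methide and stops at the aldehyde, whose phenoxide resists further oxidation.

Step 17
Reactants: 24 vanillin
Product: 25 ArA-CHO (O-TIPS-vanillin)
Conditions: TIPSCl, imidazole, DMF, rt
Reagents that add atoms: triisopropylsilyl chloride CC(C)[Si](Cl)(C(C)C)C(C)C
Why: Standard phenol silylation uses the same fluoride-labile group as on ring C.

Step 18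
Reactants: 25 ArA-CHO; 26 4-vinyl-1,3-dioxolan-2-one (vinylethylene carbonate, racemic)
Product: 27 (1R,2S)-1-ArA-2-vinylpropane-1,3-diol
Conditions: [Ir(cod)Cl]2 (2.5 mol%), (R)-SEGPHOS (5 mol%), 4-cyano-3-nitrobenzoic acid (10 mol%), Cs2CO3 (20 mol%), i-PrOH (2 equiv), THF, 90 °C
Reagents that add atoms: none
Why: In this Krische transfer-hydrogenative carbonyl (hydroxymethyl)allylation, ionisation and decarboxylation give a hydroxymethyl-substituted (E)-σ-allyliridium that adds through a closed chair transition state to the Re face, setting C2 (R) and C1 (S) with anti relative configuration.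

Step 19
Reactants: 27 diol
Product: 28 (1R,2S)-1-ArA-2-[(tert-butyldimethylsilyloxy)methyl]but-3-en-1-ol
Conditions: TBSCl (1.05 equiv), imidazole, CH2Cl2, 0 °C
Reagents that add atoms: tert-butyldimethylsilyl chloride CC(C)(C)[Si](C)(C)Cl
Why: Sterically controlled silylation takes the primary hydroxyl in preference to the secondary benzylic one.

Step 20
Reactants: 28 homoallylic alcohol
Product: 30 (1R,2S)-1-ArA-2-[(tert-butyldimethylsilyloxy)methyl]butane-1,4-diol, via B-alkyl-9-BBN 29 (not isolated)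
Conditions: 9-BBN (2.5 equiv), THF, 0 °C to rt; NaBO3·4H2O, THF/H2O, rt
Reagents that add atoms: sodium perborate [Na+].[Na+].O[B-]1(O)OO[B-](O)(O)OO1
Why: Anti-Markovnikov hydroboration–oxidation of the terminal vinyl group, with perborate as a mild oxidant, spares the aryl silyl ether.

Step 21
Reactants: 30 1,4-diol
Product: 32 (4S,5R)-5-ArA-4-[(tert-butyldimethylsilyloxy)methyl]dihydrofuran-2(3H)-one, via lactol 31 (not isolated)
Conditions: TEMPO (20 mol%), PhI(OAc)2 (2.5 equiv), CH2Cl2, rt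
Reagents that add atoms: none
Why: TEMPO/PhI(OAc)2 oxidative lactonisation oxidises only the primary alcohol, the benzylic OH traps the aldehyde as lactol, and a second oxidation gives the trans lactone with both centres intact.

Step 22
Reactants: 32 silyl lactone
Product: 33 (4S,5R)-5-ArA-4-(hydroxymethyl)dihydrofuran-2(3H)-one
Conditions: CSA (10 mol%), MeOH/CH2Cl2, 0 °C to rt
Reagents that add atoms: none
Why: Acid methanolysis cleaves the primary alkyl TBS ether much faster than the acid-robust aryl TIPS ether.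

Step 23
Reactants: 33 hydroxy lactone; 20 ArB-CH2 trichloroacetimidate
Product: 34 (4S,5R)-5-ArA-4-[(ArB-methoxy)methyl]dihydrofuran-2(3H)-one
Conditions: La(OTf)3 (5 mol%), 20 (1.3 equiv), toluene, rt
Reagents that add atoms: none
Why: Lewis-acid-catalysed trichloroacetimidate benzylation etherifies the single free OH without base, so the lactone is safe, and joining two enantioenriched halves turns residual minor enantiomers into separable diastereomers.

Step 24
Reactants: 34 lactone ether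
Product: 36 (4S,5R)-3-diazo-5-ArA-4-[(ArB-methoxy)methyl]dihydrofuran-2(3H)-one, via trifluoroacetyl lactone 35 (not isolated)
Conditions: LiHMDS, THF, −78 °C; CF3CO2CH2CF3; 5% HCl wash; then p-ABSA, Et3N, H2O (1 equiv), MeCN, rt
Reagents that add atoms: 4-acetamidobenzenesulfonyl azide CC(=O)Nc1ccc(cc1)S(=O)(=O)N=[N+]=[N-]
Why: Danheiser detrifluoroacetylative diazo transfer activates the only enolisable position transiently and installs the diazo group on a simple lactone without disturbing C1 or C2.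

Step 25
Reactants: 36 diazo lactone
Product: 37 (1S,2R,5R,6S)-2-ArA-6-ArB-3,7-dioxabicyclo[3.3.0]octan-4-one (2-exo,6-endo furofuranone)
Conditions: Rh2(OAc)4 (2 mol%), CH2Cl2 (0.01 M), reflux, slow addition
Reagents that add atoms: none
Why: Intramolecular 1,5 rhodium-carbenoid C–H insertion into the benzylic, oxygen-activated C–H forms C5–C6 and the second ring; the tether allows only the cis fusion at C5, and the aryl group takes the pseudo-equatorial site of the chair-like insertion transition state, which is the known route to the 6-endo aryl in endo,exo-furofuranones.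

Step 26
Reactants: 37 furofuranone
Product: 38 (2S,3S,4S)-2-ArB-3-(hydroxymethyl)-4-[(R)-hydroxy(ArA)methyl]tetrahydrofuran
Conditions: LiAlH4, THF, 0 °C
Reagents that add atoms: none
Why: Hydride reduction opens the lactone to the 1,4-diol without touching any C–H stereocentre or the silyl ethers.

Step 27
Reactants: 38 diol
Product: 40 (1S,2R,5S,6S)-2-ArA-6-ArB-3,7-dioxabicyclo[3.3.0]octane, via primary mesylate 39 (not isolated)
Conditions: MsCl (1.1 equiv), Et3N, CH2Cl2, 0 °C to rt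
Reagents that add atoms: none
Why: Selective mesylation of the primary alcohol and 5-exo-tet intramolecular Williamson closure by the benzylic OH retain C2, and any competing benzylic ionisation would lead to the same 2-exo product.

Step 28
Reactants: 40 tetrasilyl furofuran
Product: 41 target
Conditions: TBAF (6 equiv), AcOH (6 equiv), THF, 0 °C to rt
Reagents that add atoms: none
Why: Buffered fluoride desilylation removes all four silyl groups under near-neutral conditions, so the acid-labile 6-endo benzylic ether and the p-hydroxybenzylic alcohol do not epimerise.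

## Compound list

1 | resorcinol | Oc1cccc(O)c1 | starting material
2 | 1,3-dimethoxybenzene | COc1cccc(OC)c1 | intermediate
3 | 2,6-dimethoxyphenyllithium | [Li]c1c(OC)cccc1OC | intermediate
4 | dimethyl (2,6-dimethoxyphenyl)boronate | COB(OC)c1c(OC)cccc1OC | intermediate
5 | 2,6-dimethoxyphenol (syringol) | COc1cccc(OC)c1O | intermediate
6 | 4-hydroxy-3,5-dimethoxybenzaldehyde (syringaldehyde) | COc1cc(C=O)cc(OC)c1O | intermediate
7 | 3,5-dimethoxy-4-(triisopropylsilyloxy)benzaldehyde | COc1cc(C=O)cc(OC)c1O[Si](C(C)C)(C(C)C)C(C)C | intermediate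
8 | ethyl diazoacetate | CCOC(=O)C=[N+]=[N-] | starting material
9 | ethyl lithiodiazoacetate | [Li]C(=[N+]=[N-])C(=O)OCC | intermediate
10 | ethyl 2-diazo-3-hydroxy-3-[3,5-dimethoxy-4-(triisopropylsilyloxy)phenyl]propanoate (racemic) | CCOC(=O)C(=[N+]=[N-])C(O)c1cc(OC)c(O[Si](C(C)C)(C(C)C)C(C)C)c(OC)c1 | intermediate
11 | ethyl 2-diazo-3-oxo-3-[3,5-dimethoxy-4-(triisopropylsilyloxy)phenyl]propanoate | CCOC(=O)C(=[N+]=[N-])C(=O)c1cc(OC)c(O[Si](C(C)C)(C(C)C)C(C)C)c(OC)c1 | intermediate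
12 | 4-bromo-2,6-dimethoxyphenol | COc1cc(Br)cc(OC)c1O | intermediate
13 | ethyl 2-(4-bromo-2,6-dimethoxyphenoxy)-3-oxo-3-[3,5-dimethoxy-4-(triisopropylsilyloxy)phenyl]propanoate (racemic) | CCOC(=O)C(Oc1c(OC)cc(Br)cc1OC)C(=O)c1cc(OC)c(O[Si](C(C)C)(C(C)C)C(C)C)c(OC)c1 | intermediate
14 | ethyl (2S,3R)-2-(4-bromo-2,6-dimethoxyphenoxy)-3-hydroxy-3-[3,5-dimethoxy-4-(triisopropylsilyloxy)phenyl]propanoate | Brc1cc(OC)c(O[C@H](C(=O)OCC)[C@H](O)c2cc(OC)c(O[Si](C(C)C)(C(C)C)C(C)C)c(OC)c2)c(OC)c1 | intermediate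
15 | (1R,2R)-2-(4-bromo-2,6-dimethoxyphenoxy)-1-[3,5-dimethoxy-4-(triisopropylsilyloxy)phenyl]propane-1,3-diol | Brc1cc(OC)c(O[C@H](CO)[C@H](O)c2cc(OC)c(O[Si](C(C)C)(C(C)C)C(C)C)c(OC)c2)c(OC)c1 | intermediate
16 | ArB-Br, the 1,3-bis-TBS ether of 15 (1R,2R) | Brc1cc(OC)c(O[C@H](CO[Si](C)(C)C(C)(C)C)[C@H](O[Si](C)(C)C(C)(C)C)c2cc(OC)c(O[Si](C(C)C)(C(C)C)C(C)C)c(OC)c2)c(OC)c1 | intermediate
17 | ArB-Li | [Li]c1cc(OC)c(O[C@H](CO[Si](C)(C)C(C)(C)C)[C@H](O[Si](C)(C)C(C)(C)C)c2cc(OC)c(O[Si](C(C)C)(C(C)C)C(C)C)c(OC)c2)c(OC)c1 | intermediate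
18 | ArB-CHO | O=Cc1cc(OC)c(O[C@H](CO[Si](C)(C)C(C)(C)C)[C@H](O[Si](C)(C)C(C)(C)C)c2cc(OC)c(O[Si](C(C)C)(C(C)C)C(C)C)c(OC)c2)c(OC)c1 | intermediate
19 | ArB-CH2OH | OCc1cc(OC)c(O[C@H](CO[Si](C)(C)C(C)(C)C)[C@H](O[Si](C)(C)C(C)(C)C)c2cc(OC)c(O[Si](C(C)C)(C(C)C)C(C)C)c(OC)c2)c(OC)c1 | intermediate
20 | ArB-CH2 2,2,2-trichloroacetimidate | N=C(OCc1cc(OC)c(O[C@H](CO[Si](C)(C)C(C)(C)C)[C@H](O[Si](C)(C)C(C)(C)C)c2cc(OC)c(O[Si](C(C)C)(C(C)C)C(C)C)c(OC)c2)c(OC)c1)C(Cl)(Cl)Cl | intermediate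
21 | p-cresol | Cc1ccc(O)cc1 | starting material
22 | 2-bromo-4-methylphenol | Cc1ccc(O)c(Br)c1 | intermediate
23 | 2-methoxy-4-methylphenol (creosol) | COc1cc(C)ccc1O | intermediate
24 | vanillin | COc1cc(C=O)ccc1O | intermediate
25 | 3-methoxy-4-(triisopropylsilyloxy)benzaldehyde | COc1cc(C=O)ccc1O[Si](C(C)C)(C(C)C)C(C)C | intermediate
26 | 4-vinyl-1,3-dioxolan-2-one (racemic) | C=CC1COC(=O)O1 | starting material
27 | (1R,2S)-1-[3-methoxy-4-(triisopropylsilyloxy)phenyl]-2-vinylpropane-1,3-diol | COc1cc([C@H](O)[C@H](CO)C=C)ccc1O[Si](C(C)C)(C(C)C)C(C)C | intermediate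
28 | (1R,2S)-2-[(tert-butyldimethylsilyloxy)methyl]-1-ArA-but-3-en-1-ol | COc1cc([C@H](O)[C@H](CO[Si](C)(C)C(C)(C)C)C=C)ccc1O[Si](C(C)C)(C(C)C)C(C)C | intermediate
29 | B-alkyl-9-borabicyclo[3.3.1]nonane from 28 | COc1cc([C@H](O)[C@H](CO[Si](C)(C)C(C)(C)C)CCB2C3CCCC2CCC3)ccc1O[Si](C(C)C)(C(C)C)C(C)C | intermediate
30 | (1R,2S)-2-[(tert-butyldimethylsilyloxy)methyl]-1-ArA-butane-1,4-diol | COc1cc([C@H](O)[C@H](CO[Si](C)(C)C(C)(C)C)CCO)ccc1O[Si](C(C)C)(C(C)C)C(C)C | intermediate
31 | (4S,5R)-5-ArA-4-[(tert-butyldimethylsilyloxy)methyl]tetrahydrofuran-2-ol (anomer mixture) | COc1cc([C@@H]2OC(O)C[C@H]2CO[Si](C)(C)C(C)(C)C)ccc1O[Si](C(C)C)(C(C)C)C(C)C | intermediate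
32 | (4S,5R)-5-ArA-4-[(tert-butyldimethylsilyloxy)methyl]dihydrofuran-2(3H)-one | COc1cc([C@@H]2OC(=O)C[C@H]2CO[Si](C)(C)C(C)(C)C)ccc1O[Si](C(C)C)(C(C)C)C(C)C | intermediate
33 | (4S,5R)-5-ArA-4-(hydroxymethyl)dihydrofuran-2(3H)-one | COc1cc([C@@H]2OC(=O)C[C@H]2CO)ccc1O[Si](C(C)C)(C(C)C)C(C)C | intermediate
34 | (4S,5R)-5-ArA-4-[(ArB-methoxy)methyl]dihydrofuran-2(3H)-one | COc1cc([C@@H]2OC(=O)C[C@H]2COCc2cc(OC)c(O[C@H](CO[Si](C)(C)C(C)(C)C)[C@H](O[Si](C)(C)C(C)(C)C)c3cc(OC)c(O[Si](C(C)C)(C(C)C)C(C)C)c(OC)c3)c(OC)c2)ccc1O[Si](C(C)C)(C(C)C)C(C)C | intermediate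
35 | 3-(trifluoroacetyl) derivative of 34 (C3 undefined, enolised) | COc1cc([C@@H]2OC(=O)C(C(=O)C(F)(F)F)[C@H]2COCc2cc(OC)c(O[C@H](CO[Si](C)(C)C(C)(C)C)[C@H](O[Si](C)(C)C(C)(C)C)c3cc(OC)c(O[Si](C(C)C)(C(C)C)C(C)C)c(OC)c3)c(OC)c2)ccc1O[Si](C(C)C)(C(C)C)C(C)C | intermediate
36 | (4S,5R)-3-diazo-5-ArA-4-[(ArB-methoxy)methyl]dihydrofuran-2(3H)-one | COc1cc([C@@H]2OC(=O)C(=[N+]=[N-])[C@H]2COCc2cc(OC)c(O[C@H](CO[Si](C)(C)C(C)(C)C)[C@H](O[Si](C)(C)C(C)(C)C)c3cc(OC)c(O[Si](C(C)C)(C(C)C)C(C)C)c(OC)c3)c(OC)c2)ccc1O[Si](C(C)C)(C(C)C)C(C)C | intermediate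
37 | (1S,2R,5R,6S)-2-ArA-6-ArB-3,7-dioxabicyclo[3.3.0]octan-4-one (cis-fused, 2-exo, 6-endo) | COc1cc([C@@H]2OC(=O)[C@@H]3[C@H]2CO[C@@H]3c2cc(OC)c(O[C@H](CO[Si](C)(C)C(C)(C)C)[C@H](O[Si](C)(C)C(C)(C)C)c3cc(OC)c(O[Si](C(C)C)(C(C)C)C(C)C)c(OC)c3)c(OC)c2)ccc1O[Si](C(C)C)(C(C)C)C(C)C | intermediate
38 | (2S,3S,4S)-2-ArB-3-(hydroxymethyl)-4-[(R)-hydroxy(ArA)methyl]tetrahydrofuran | COc1cc([C@H](O)[C@@H]2CO[C@H](c3cc(OC)c(O[C@H](CO[Si](C)(C)C(C)(C)C)[C@H](O[Si](C)(C)C(C)(C)C)c4cc(OC)c(O[Si](C(C)C)(C(C)C)C(C)C)c(OC)c4)c(OC)c3)[C@@H]2CO)ccc1O[Si](C(C)C)(C(C)C)C(C)C | intermediate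
39 | primary methanesulfonate of 38 | COc1cc([C@H](O)[C@@H]2CO[C@H](c3cc(OC)c(O[C@H](CO[Si](C)(C)C(C)(C)C)[C@H](O[Si](C)(C)C(C)(C)C)c4cc(OC)c(O[Si](C(C)C)(C(C)C)C(C)C)c(OC)c4)c(OC)c3)[C@@H]2COS(C)(=O)=O)ccc1O[Si](C(C)C)(C(C)C)C(C)C | intermediate
40 | (1S,2R,5S,6S)-2-ArA-6-ArB-3,7-dioxabicyclo[3.3.0]octane (2-exo, 6-endo) | COc1cc([C@@H]2OC[C@@H]3[C@H]2CO[C@@H]3c2cc(OC)c(O[C@H](CO[Si](C)(C)C(C)(C)C)[C@H](O[Si](C)(C)C(C)(C)C)c3cc(OC)c(O[Si](C(C)C)(C(C)C)C(C)C)c(OC)c3)c(OC)c2)ccc1O[Si](C(C)C)(C(C)C)C(C)C | intermediate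
41 | (1S,2R,5S,6S)-2-(4-hydroxy-3-methoxyphenyl)-6-{4-[(1R,2R)-1,3-dihydroxy-1-(4-hydroxy-3,5-dimethoxyphenyl)propan-2-yloxy]-3,5-dimethoxyphenyl}-3,7-dioxabicyclo[3.3.0]octane | COc1cc([C@@H]2OC[C@@H]3[C@H]2CO[C@@H]3c2cc(OC)c(O[C@H](CO)[C@H](O)c3cc(OC)c(O)c(OC)c3)c(OC)c2)ccc1O | target

## Step count

- **Total step count:** 28.
- **Longest linear sequence:** 18 steps (1, 2, 3, 4, 5, 6, 8, 9, 10, 11, 12, 13, 23, 24, 25, 26, 27, 28). The ring-A branch contributes 9 steps in parallel, and step 7 is a one-step branch.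

## Steps most likely to fail

**Step 9 (the new ATH–DKR).**
- Risks: the electron-rich ketone may reduce slowly, or the syn/anti preference may be lower than expected with the bulky aryloxy group.
- The fallback uses known chemistry (an Evans syn glycolate aldol), sets out from 12 and 7, and comes back at 15.
- Phenol 12 is alkylated with chloroacetic acid (NaOH, H2O, reflux) to 2-(4-bromo-2,6-dimethoxyphenoxy)acetic acid F1. This acid is coupled (DCC, DMAP, CH2Cl2) with (S)-4-benzyloxazolidin-2-one to the N-(aryloxyacetyl)oxazolidinone F2. Enolisation with Bu2BOTf/i-Pr2NEt and addition of aldehyde 7 at −78 °C gives the (2S,3R) syn aldol adduct F3. LiBH4 (THF/MeOH, 0 °C) then removes the auxiliary reductively and delivers diol 15.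

**Step 23 (fragment union).**
- Risks: the Lewis acid may ionise the benzylic silyl ether of 20, or may isomerise hydroxy lactone 33 by translactonisation.
- The fallback moves the union to the acyclic diol under neutral conditions, sets out from 19 and 27, and comes back at 34.
- Alcohol 19 is converted (CBr4, PPh3, CH2Cl2, 0 °C) into the benzylic bromide F4. Diol 27 is heated with Bu2SnO (toluene, Dean–Stark) to the six-membered dibutylstannylene acetal F5. This acetal is alkylated by F4 (CsF, DMF, rt) at the primary oxygen to give the mono-ether F6. Treatment with 9-BBN, then NaBO3, gives the 1,4-diol F7. TEMPO/PhI(OAc)2 then closes the lactone to 34.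

**Step 25 (C–H insertion).**
- Risks: 1,2-hydride shift to the butenolide, attack on ring B, or an eroded endo preference in this large substrate.
- The fallback is the classical lactone-aldol/tetraol route, sets out from 27 and from aldehyde 18 (isolated by leaving out NaBH4 in step 12), and comes back at 40.
- Diol 27 is hydroborated and oxidised (9-BBN; NaBO3) to the triol F8. TEMPO/PhI(OAc)2 oxidises the less hindered primary alcohol and the lactol closes on the other primary hydroxyl, giving the β-substituted lactone F9.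
- The dianion of F9 (LDA, 2.2 equiv, THF, −78 °C) adds to 18 anti to the β-substituent. It reacts through the chair transition state of the fixed E-enolate to give the 3,4-trans anti aldol F10.
- LiAlH4 gives the tetraol F11. MsCl (2.1 equiv) in pyridine at 0 °C gives the bis(primary mesylate) F12. Both rings of F12 close by 5-exo-tet attack of the benzylic hydroxyls, with retention at C2 and C6, to give 40.

## Further compounds

F1 | step 9 | 2-(4-bromo-2,6-dimethoxyphenoxy)acetic acid | OC(=O)COc1c(OC)cc(Br)cc1OC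
F2 | step 9 | (S)-4-benzyl-3-[2-(4-bromo-2,6-dimethoxyphenoxy)acetyl]oxazolidin-2-one | O=C(COc1c(OC)cc(Br)cc1OC)N1[C@@H](Cc2ccccc2)COC1=O
F3 | step 9 | (S)-4-benzyl-3-[(2S,3R)-2-(4-bromo-2,6-dimethoxyphenoxy)-3-hydroxy-3-ArC-propanoyl]oxazolidin-2-one | Brc1cc(OC)c(O[C@H](C(=O)N2[C@@H](Cc3ccccc3)COC2=O)[C@H](O)c2cc(OC)c(O[Si](C(C)C)(C(C)C)C(C)C)c(OC)c2)c(OC)c1
F4 | step 23 | ArB-CH2Br | BrCc1cc(OC)c(O[C@H](CO[Si](C)(C)C(C)(C)C)[C@H](O[Si](C)(C)C(C)(C)C)c2cc(OC)c(O[Si](C(C)C)(C(C)C)C(C)C)c(OC)c2)c(OC)c1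
F5 | step 23 | (4R,5S)-2,2-dibutyl-4-ArA-5-vinyl-1,3,2-dioxastanninane | CCCC[Sn]1(CCCC)OC[C@H](C=C)[C@H](c2ccc(O[Si](C(C)C)(C(C)C)C(C)C)c(OC)c2)O1
F6 | step 23 | (1R,2S)-1-ArA-2-[(ArB-methoxy)methyl]but-3-en-1-ol | COc1cc([C@H](O)[C@H](COCc2cc(OC)c(O[C@H](CO[Si](C)(C)C(C)(C)C)[C@H](O[Si](C)(C)C(C)(C)C)c3cc(OC)c(O[Si](C(C)C)(C(C)C)C(C)C)c(OC)c3)c(OC)c2)C=C)ccc1O[Si](C(C)C)(C(C)C)C(C)C
F7 | step 23 | (1R,2S)-1-ArA-2-[(ArB-methoxy)methyl]butane-1,4-diol | COc1cc([C@H](O)[C@H](COCc2cc(OC)c(O[C@H](CO[Si](C)(C)C(C)(C)C)[C@H](O[Si](C)(C)C(C)(C)C)c3cc(OC)c(O[Si](C(C)C)(C(C)C)C(C)C)c(OC)c3)c(OC)c2)CCO)ccc1O[Si](C(C)C)(C(C)C)C(C)C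
F8 | step 25 | (1R,2S)-1-ArA-2-(hydroxymethyl)butane-1,4-diol | COc1cc([C@H](O)[C@H](CO)CCO)ccc1O[Si](C(C)C)(C(C)C)C(C)C
F9 | step 25 | (4S)-4-[(R)-hydroxy(ArA)methyl]dihydrofuran-2(3H)-one | COc1cc([C@H](O)[C@@H]2COC(=O)C2)ccc1O[Si](C(C)C)(C(C)C)C(C)C
F10 | step 25 | (3R,4S)-3-[(S)-hydroxy(ArB)methyl]-4-[(R)-hydroxy(ArA)methyl]dihydrofuran-2(3H)-one | COc1cc([C@H](O)[C@@H]2COC(=O)[C@H]2[C@H](O)c2cc(OC)c(O[C@H](CO[Si](C)(C)C(C)(C)C)[C@H](O[Si](C)(C)C(C)(C)C)c3cc(OC)c(O[Si](C(C)C)(C(C)C)C(C)C)c(OC)c3)c(OC)c2)ccc1O[Si](C(C)C)(C(C)C)C(C)C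
F11 | step 25 | (1R,2S,3S,4S)-1-ArA-4-ArB-2,3-bis(hydroxymethyl)butane-1,4-diol | COc1cc([C@H](O)[C@H](CO)[C@@H](CO)[C@H](O)c2cc(OC)c(O[C@H](CO[Si](C)(C)C(C)(C)C)[C@H](O[Si](C)(C)C(C)(C)C)c3cc(OC)c(O[Si](C(C)C)(C(C)C)C(C)C)c(OC)c3)c(OC)c2)ccc1O[Si](C(C)C)(C(C)C)C(C)C
F12 | step 25 | bis(primary methanesulfonate) of F11 | COc1cc([C@H](O)[C@H](COS(C)(=O)=O)[C@@H](COS(C)(=O)=O)[C@H](O)c2cc(OC)c(O[C@H](CO[Si](C)(C)C(C)(C)C)[C@H](O[Si](C)(C)C(C)(C)C)c3cc(OC)c(O[Si](C(C)C)(C(C)C)C(C)C)c(OC)c3)c(OC)c2)ccc1O[Si](C(C)C)(C(C)C)C(C)C
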